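(The readings are calculated for an exercise.)

Two questions stood over these flasks, and I approached both through how much substrate the coupling partner could consume.

* [target] at the end for Wednesday's, Friday's, Monday's, Saturday's, Sunday's, in this order
* the shape of the row from first to last (falls all the way / rises all the way / rises, then falls / falls, then rises / hardly changes)

| flask | substrate | coupling partner | remark | time |
|---|---|---|---|---|
| winter | 2.3 mM | 9 mM | run made earlier |  |
| summer | 13 mM | 9 mM | run made earlier |  |
| Wednesday's | 2.0 mM | 9.00 mM |  | 3.0 d |
| Friday's | 3.0 mM | 9.00 mM |  | 3.0 d |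
| Monday's | 4.0 mM | 9.00 mM |  | 3.0 d |
| Saturday's | 6.0 mM | 9.00 mM |  | 3.0 d |
| Sunday's | 10 mM | 9.00 mM |  | 3.0 d |

- winter (time / h: target / %, substrate / %): 6.00: 0.9, 7.9; 20.0: 5.2, 0.1; 30.0: 9.2, 0; 48.0: 20.5, 0
- summer (time / h: target / %, substrate / %): 12.0: 0.7, 49.5; 25.0: 1.3, 40.7; 40.0: 1.4, 35.9; 48.0: 1.9, 34.3

(scatter of a reading: 0.5 percentage points)

- "hardly changes" means that all values lie within two and a half points (for a concentration: within two and a half percent of the largest)

In the summer run the substrate fell from 35.9 % at 40.0 h to 34.3 % at 48.0 h, a slow fall by then, so I reckoned what it had lost: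

lost = 13 mM × (fraction gone) = 8.54 mM

I called this the stall: the substrate that this charge of partner could consume, as read from the summer run. It lay close to the partner charge of 9 mM.

On a first round I let target follow the charge, so the row rose up to the stall. Put back against the runs, that failed: the summer run showed 1.9 % of target at 48.0 h, less than the winter run's 20.5 %. On the second round I therefore let the yield shrink with the charge:

target ∝ charge × (stall − charge)

top of the row = stall / 2 = 4.27 mM

A row rising all the way needed that top at Sunday's 10 mM or beyond, and so a stall of 20.0 mM. The stall I had read was lower by a factor of 2.34. I committed to a rise and a fall, with Sunday's flask charged above the stall and reckoned to keep 1.46 mM of substrate.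

The forecast gave 0.75 mM, 1 mM, 1.1 mM, 1 mM and 0.45 mM, a row that rises, then falls, reasoning that “one partner is consumed per substrate”.

The flasks gave 0.688 mM, 1.00 mM, 1.24 mM, 1.14 mM and 0.500 mM: the row rises, then falls, turning at 4.7 mM.

    intermediate C → intermediate D (k = 0.110 h⁻¹)
    intermediate B → target (k = 0.0980 h⁻¹)
    substrate + intermediate D → side product (k = 23.0 L mol⁻¹ h⁻¹)
    coupling partner + intermediate A → intermediate B (k = 7.50 L mol⁻¹ h⁻¹)
    substrate + coupling partner ⇌ intermediate A (K = 3200 L mol⁻¹, k = 72.0 L mol⁻¹ h⁻¹)
    coupling partner + intermediate A → intermediate C (k = 300 L mol⁻¹ h⁻¹)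
    intermediate D → intermediate B (k = 0.00820 h⁻¹)

Sunday's flask, charged above the stall, ended with the partner, the limiting reagent, at 0.337 % of its charge and substrate at 17.9 %, which is 1.79 mM against my 1.46 mM. Wednesday's flask, charged below the stall, ended with its substrate at 0 %, yet intermediate D still held 58.6 % of the charge and target 34.4 %. Wednesday's target depended on the step from intermediate D to intermediate B: the same flask without that step gave 0.0483 mM instead of 0.688 mM.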